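## Structural features

The target is a biflavone ether without any stereocentre: two 2-arylchromen-4-one units are joined only by an oxygen bridge between C4' of ring B of unit 1 and C8 of ring A of unit 2. Unit 1 is a 5-hydroxy-7-methoxyflavone whose ring B is para-disubstituted. Unit 2 is a 5,7-dihydroxy-2-(4-hydroxyphenyl)chromone with the aryloxy group at C8, so its ring A is a fully differentiated 1,2,3,5-tetraoxygenated benzene (O1 on C8a, the ether on C8, hydroxyls on C7 and C5). The molecule holds four free phenols, one methyl ether that must outlast every deprotection, and two pyranone rings that open under strong hydroxide or hot mineral acid. The real difficulty is regiochemical: C8 and C6 of unit 2 are both flanked by oxygen, and once O5 of unit 2 is free, opening and reclosure of ring C (a Wessely–Moser shift) can move the ether from C8 to C6. The C8 position must therefore be settled before ring C exists, and O5 must stay masked until a last, neutral step. A second difficulty is the diaryl ether, whose phenolic partner is di-ortho-substituted, electron-rich and easily oxidised. The key step uses the fact that C4 of unit 2 can be a formyl carbon on C4a, ortho to the C8a hydroxyl: that hydroxyl steers trivalent rhodium to the formyl C-H bond and later becomes O1, so C3-C4 and O1-C2 of ring C are made in one operation on a ring A whose four oxygens are already in place.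

## Logic of the disconnections

20 ⇒ 19. The three benzyl-oxygen bonds on O5 and O7 of unit 2 and on O4''' are cut first. Keeping unit 2 fully masked until the end means no earlier acid or base meets a free O5 next to C4, so the ether cannot shift from C8 to C6. The gain is that 19 is one lipophilic compound whose only free hydroxyl is the chelated O5 of unit 1. The forward step must be neutral and must spare the methyl ether, the diaryl ether and both C2-C3 double bonds.

19 ⇒ 18. The O1-C2 bond of unit 1 is cut, opening ring C of unit 1 to an o-hydroxyaryl 1,3-diketone. The two phenolic oxygens beside the ketone in 18 are equivalent, so closure has no regiochemical choice and the other oxygen is left as the free O5. The forward cyclodehydration must dehydrate the hemiketal without removing benzyl ethers.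

18 ⇒ 15 + 16 (through 17). The C2-C3 bond of unit 1 is cut between the methylene carbon and the carbonyl carbon on ring B. This is the largest simplification of the plan: complete unit 2 with a para-carboxyphenyl ether (15) on one side, and a commercial symmetrical ketone (16) holding O5, the methylated O7 and C4 of unit 1 on the other. The forward step must acylate carbon of 16 without protecting its phenols, and 17 must be made and used under conditions the pyranone of unit 2 tolerates.

15 ⇒ 14. Only the ester C-O bond is changed. The carboxyl group travels as a methyl ester because it activates 6 for substitution, is inert to peracid, to methanolic acid, to the magnesium phenoxide and to cationic rhodium, and would direct C-H activation itself if free. A tert-butyl ester was weighed and rejected: its acidic removal would collide with the MOM cleavage and with the benzyl ether next to C4. The forward hydrolysis must not open ring C of unit 2.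

14 ⇒ 9 + 12 (through 13). The key cut removes C3-C4 and O1-C2 of unit 2, and with them ring C. It leaves 9, in which C4 is a formyl carbon beside the free C8a hydroxyl, and 12, which supplies C3, C2 and ring B with O4''' benzylated. The design of 9 is kept deliberately:
- the oxygen on the other side of the formyl group (future O5) is benzylated, so only one oxygen can direct the metal and close the ring;
- the ether already sits on the carbon that becomes C8;
- all protecting groups are benzyl, so one final operation removes them.

The forward step must select the formyl C-H bond over all aryl C-H bonds and must not disturb the benzyl ethers or the ester.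

12 ⇒ 10 (through 11). The bond between the carbonyl carbon and the ylide carbon is cut, giving a commercial acid and a one-carbon sulfoxonium reagent. The forward step needs excess methylide, because the first-formed acyl sulfoxonium salt is acidic.

9 ⇒ 8. The C4a-C4 bond (aryl-formyl) is cut. Placing the formyl group last on ring A lets the free hydroxyl choose the site, which turns the C8/C6 question into a question of which oxygen is free. The forward formylation must be strictly ortho, because the carbon para to the hydroxyl is equally activated.

8 ⇒ 7. The acetal O-C bond of the MOM group is cut. The MOM ether differentiates the oxygen that becomes O1 from the two benzylated oxygens and from the oxygen that is arylated. Its removal must spare benzyl ethers and the ester.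

7 ⇒ 5 + 6. The bond between the bridging oxygen and C4' of ring B of unit 1 is cut. This separates a commercial fluoroarene from the tetraoxygenated ring and uses the ester as activating group. The forward substitution has to work with a hindered, oxidation-prone phenoxide.

5 ⇒ 3 (through 4). The phenolic C-O bond is traced back to a C-CHO bond. The original formyl group first differentiates the three oxygens of the starting material through its hydrogen bond and is then exchanged for the fourth oxygen. The forward oxidation must migrate the aryl group, not hydride.

3 ⇒ 2 ⇒ 1. The MOM and benzyl O-C bonds are cut in turn. The chelated hydroxyl of 1 is the last to be alkylated, so two benzyl groups go on first and the MOM group takes the remaining oxygen. The forward benzylation must stop at the dibenzyl stage.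

## Other disconnections considered

Alternative 1: The cut is at C8-C8a and C5-C4a of unit 2, which dissolves ring A. C5 to C8 with O5, O7 and the bridging oxygen come from the bis-silyl dienol ether A1, which already carries all of unit 1. C4a, C8a and ring C come from the sulfinylpyranone A2. In the forward step the aryloxy-bearing terminus of A1 would add to C6 of A2 (Mukaiyama–Michael), the sulfinyl-stabilised enolate at C5 would close on the ester carbon of the former diene (Dieckmann type), and syn-elimination of the sulfinyl group would aromatise ring A to A3, the 4'''-O-benzyl ether of 20.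
- In its favour: it is the most convergent plan. Unit 1 would enter as the commercial flavone genkwanin A4 (alkylated on O4' with a γ-halo β-ketoester, then silylated). The hindered diaryl ether is never made by substitution at an aromatic carbon, O5 and O7 of unit 2 appear directly as free phenols, and a single hydrogenolysis would finish the synthesis.
- Against it here: A2 needs a sequence of its own. The nucleophilic carbon of A1 is the one carrying the bulky aryloxy group. After conjugate addition the pyranone may open by β-elimination of its ring oxygen and not close. The Lewis acid that activates A2 also meets the pyranone of unit 1. A3 would form with O5 of unit 2 free under acidic conditions, which is when the ether can move from C8 to C6.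
- Comparison: on structure both plans fix the ether at C8 by construction, and alternative 1 is the better one in convergence and in operations after the key step (one against four). On mechanism the chosen step is a catalytic annulation with close precedent on salicylaldehydes and only one possible closure, whereas the domino sequence has at least one competing pathway, so the chosen plan is the safer one. Overall step count would probably be similar, because the steps saved at the end are spent on A1 and A2.

Alternative 2: The cut is at C3'-C4' and C5'-C6' of ring B of unit 1. The bridging oxygen stays on a two-carbon aryl ethynyl ether A6, and the other four ring carbons with the ester come from methyl coumalate A5. In the forward step A6 adds to A5 in an inverse-electron-demand Diels–Alder reaction, its nucleophilic terminal carbon bonding to C6 of the pyranone. Decarboxylative cycloreversion of the bridged lactone then gives the para-aryloxybenzoate A7, which is the same compound as 7.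
- In its favour: the ether is made without substitution at an aromatic carbon, so the hindrance of the phenoxide does not matter; on this point it is better than step 4. A5 is cheap, and the polarisation of both partners leads to the para pattern. Because A7 equals 7, everything downstream, the key step included, stays unchanged.
- Against it here: A6 would need two further operations from 5 (a vinylation–elimination sequence with an alkyllithium) beside MOM and benzyl ethers that invite ortho-lithiation. An electron-rich aryl ynol ether is thermally and hydrolytically labile, and the cycloaddition usually needs heat.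
- Comparison: on structure the two plans are equal, since they give the same compound. On mechanism a pericyclic step is less sensitive to steric hindrance than addition–elimination, which is a point for the alternative. On step economy it is two operations longer. It also does not touch ring C of unit 2, so it is a reserve for step 4 and not a substitute for the key step.

Alternative 3: The cut is at C8a-C4a and C5-C6 of ring A of unit 2, with C8a-C8 opened and re-formed on the way. C8a, C8 with its aryloxy group, C7 and C6 come from the cyclobutenone A8; C4a and C5 come from the silyloxyalkyne A9. On heating, A8 would open to a vinylketene that adds A9 in a [2+2] reaction. Opening of the new four-membered ring, 6π closure and tautomerisation would give phenol A10, whose only free hydroxyl is the future O1.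
- In its favour: the 1,2,3,5-tetraoxygenated ring with exactly one free hydroxyl arises in one neutral thermal step. That would replace the selective benzylation, the MOM group, the Baeyer–Villiger oxidation, the oxidation-prone 5 and the substitution of step 4, and on these points it is better than the chosen plan. A10 is the silyl analogue of 8 and would enter at step 6, so the key step stays the same.
- Against it here: A8 is not a commercial type of compound and would come from a ketene [2+2] reaction with A9, which itself needs several steps. Such heteroatom-substituted cyclobutenones and their ketenes are sensitive. The aryl silyl ethers are less robust than benzyl ethers towards LiOH and the lithium amide of steps 9 and 10. The bulky silyl ether beside the formylation site would slow step 6 and the rhodium step. A silyl/benzyl pair at the end means two deprotections or a change of the group on O4'''.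
- Comparison: on structure the plans are equal, since both settle the C8 ether and the free C8a hydroxyl before ring C is made. On mechanism the alternative sets the pattern by orbital-controlled steps with no regiochemical choice, which is elegant but less tested with these substituents than hydrogen-bond-guided alkylation and chelation-guided formylation. Step economy is about equal, because the four steps saved are spent on A8, A9 and the protecting-group change.

Key step: step 8

Remark on the chemistry: unit 1 is the 5-hydroxy-7-methoxyflavone half and unit 2 the 8-aryloxy half. C3', C4' refer to ring B of unit 1 and O4''' to the phenol oxygen of ring B of unit 2. The target has no stereocentre, so no configuration has to be set. The atom mapping of 9, 12 and 14 onto unit 2 (formyl carbon = C4, phenol oxygen = O1, aryloxy on C8) was checked and is consistent with the target.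

## Route

Step 1
Reactants: 1 2,4,6-trihydroxybenzaldehyde
Product: 2 2,4-dibenzyloxy-6-hydroxybenzaldehyde
Conditions: BnBr (2.05 equiv), K2CO3 (2.1 equiv), DMF, 0 °C → rt
Reagents that add atoms: benzyl bromide, BrCc1ccccc1
Why: Williamson etherification; the 4-hydroxyl and one ortho hydroxyl are alkylated, while the last ortho hydroxyl is held in a hydrogen bond to the formyl oxygen and is the least nucleophilic, so two equivalents of halide should stop mainly at the 2,4-diether.

Step 2
Reactants: 2 2,4-dibenzyloxy-6-hydroxybenzaldehyde
Product: 3 2,4-dibenzyloxy-6-(methoxymethoxy)benzaldehyde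
Conditions: MOMCl, i-Pr2NEt, CH2Cl2, 0 °C → 40 °C
Reagents that add atoms: chloromethyl methyl ether, COCCl
Why: O-alkylation of the chelated phenol to a mixed acetal under amine base; the MOM group marks this oxygen as the future O1 of unit 2 and is orthogonal to the benzyl ethers.

Step 3
Reactants: 3 2,4-dibenzyloxy-6-(methoxymethoxy)benzaldehyde
Product: 5 2,4-dibenzyloxy-6-(methoxymethoxy)phenol, via aryl formate 4 (not isolated)
Conditions: mCPBA, CH2Cl2, 0 °C → rt; aq. NaHCO3/Na2S2O3 wash; then K2CO3 (cat.), degassed MeOH, rt
Reagents that add atoms: meta-chloroperbenzoic acid, OOC(=O)c1cccc(Cl)c1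
Why: Baeyer–Villiger (Dakin-type) oxidation; in the Criegee adduct of this 2,4,6-trioxygenated benzaldehyde the electron-rich aryl group migrates in preference to hydride and gives formate 4, which catalytic methanolysis cleaves to the phenol, while MOM and benzyl ethers are inert to both stages.

Step 4
Reactants: 5 2,4-dibenzyloxy-6-(methoxymethoxy)phenol; 6 methyl 4-fluorobenzoate
Product: 7 methyl 4-[2,4-dibenzyloxy-6-(methoxymethoxy)phenoxy]benzoate
Conditions: Cs2CO3, DMSO, 110 °C, Ar
Reagents that add atoms: none
Why: Nucleophilic aromatic substitution by addition–elimination; the caesium phenoxide adds para to the ester of 6 and fluoride leaves from the Meisenheimer adduct, and because the neighbouring oxygen is a MOM ether only the oxygen destined to be the C8 ether can react.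

Step 5
Reactants: 7 methyl 4-[2,4-dibenzyloxy-6-(methoxymethoxy)phenoxy]benzoate
Product: 8 methyl 4-(2,4-dibenzyloxy-6-hydroxyphenoxy)benzoate
Conditions: conc. HCl (cat.), MeOH/THF, 50 °C
Reagents that add atoms: none
Why: Acid-catalysed acetal exchange with methanol removes the MOM group; benzyl ethers and the diaryl ether are stable to dilute acid, and the methyl ester cannot be scrambled because methanol is the solvent.

Step 6
Reactants: 8 methyl 4-(2,4-dibenzyloxy-6-hydroxyphenoxy)benzoate
Product: 9 methyl 4-(4,6-dibenzyloxy-3-formyl-2-hydroxyphenoxy)benzoate
Conditions: MgCl2, Et3N, (CH2O)n, MeCN, 80 °C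
Reagents that add atoms: paraformaldehyde (reacts as formaldehyde), C=O
Why: Magnesium-mediated ortho-formylation (Casnati–Skattebøl); formaldehyde is delivered inside the magnesium phenoxide chelate to the only free ortho carbon and the benzylic alkoxide is then oxidised by hydride transfer to a second formaldehyde, so the equally activated carbon para to the hydroxyl is not reached.

Step 7
Reactants: 10 4-benzyloxybenzoic acid
Product: 12 1-(4-benzyloxyphenyl)-2-(dimethyloxosulfanylidene)ethanone, via 4-benzyloxybenzoyl chloride 11 (not isolated)
Conditions: (COCl)2, DMF (cat.), CH2Cl2, 0 °C → rt, evaporate; then Me3S(O)I (3 equiv), KOt-Bu (3 equiv), THF, reflux, cool to 0 °C, add 11, → rt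
Reagents that add atoms: trimethylsulfoxonium iodide, C[S+](C)(C)=O.[I-]; oxalyl chloride, ClC(=O)C(Cl)=O (supplies only the chlorine of 11, which is lost again on the way to 12)
Why: Acid chloride formation through the chloroiminium catalyst, then C-acylation of dimethylsulfoxonium methylide (Corey–Chaykovsky reagent); a second equivalent of the methylide removes the acidic proton of the acylated salt and gives the stabilised β-keto sulfoxonium ylide.

Step 8
Reactants: 9 methyl 4-(4,6-dibenzyloxy-3-formyl-2-hydroxyphenoxy)benzoate; 12 1-(4-benzyloxyphenyl)-2-(dimethyloxosulfanylidene)ethanone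
Product: 14 methyl 4-[5,7-dibenzyloxy-2-(4-benzyloxyphenyl)-4-oxochromen-8-yl]oxybenzoate, via 1,3-diketone 13 (not isolated)
Conditions: [Cp*RhCl2]2 (4 mol %), AgSbF6 (16 mol %), NaOAc (0.5 equiv), PivOH (1 equiv), 12 (1.5 equiv), ClCH2CH2Cl, 90 °C, N2
Reagents that add atoms: none
Why: AgSbF6 strips chloride from the dimer to give a cationic Cp*Rh species of trivalent rhodium, which binds the phenoxide of 9; carboxylate-assisted cleavage of the neighbouring formyl C-H bond then gives a five-membered O,C-chelated acyl-rhodium complex. Ylide 12 binds through carbon and expels dimethyl sulfoxide to leave a rhodium α-oxo carbene, 1,1-migratory insertion of the acyl group makes the C3-C4 bond, and protonation by pivalic acid releases diketone 13 and returns the catalyst. The C8a hydroxyl of 13 then adds to the aryl ketone in a 6-exo-trig closure and the hemiketal loses water in the acidic medium, which forms O1-C2 and ring C as a 4-pyranone. The closest known reaction type is the annulation of salicylaldehydes with aroyl sulfoxonium ylides to flavones by formyl C-H activation at trivalent rhodium. No stereocentre is formed. The step needs selectivity for the formyl C-H bond over the aryl C-H bonds and over self-annulation of the ylide, which the five-membered chelate secures because every competing aryl C-H bond would need a larger or unchelated metallacycle; the excess of 12 covers what self-annulation consumes. It also needs a single direction of ring closure, which is secured because the oxygen on the other side of the acyl group (future O5) is benzylated, so the only free oxygen next to the new diketone is the one on C8a and the aryloxy group ends at C8.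

Step 9
Reactants: 14 methyl 4-[5,7-dibenzyloxy-2-(4-benzyloxyphenyl)-4-oxochromen-8-yl]oxybenzoate
Product: 15 4-[5,7-dibenzyloxy-2-(4-benzyloxyphenyl)-4-oxochromen-8-yl]oxybenzoic acid
Conditions: LiOH·H2O (3 equiv), THF/MeOH/H2O, rt; then 1 M HCl to pH 3
Reagents that add atoms: lithium hydroxide monohydrate (hydroxide oxygen), [Li+].[OH-].O
Why: Saponification of an unhindered aryl methyl ester by acyl-oxygen cleavage; at room temperature the 2-aryl-4-pyranone, deactivated by its 5,7-dialkoxy groups, should not be opened, and benzyl ethers are inert.

Step 10
Reactants: 15 4-[5,7-dibenzyloxy-2-(4-benzyloxyphenyl)-4-oxochromen-8-yl]oxybenzoic acid; 16 2',6'-dihydroxy-4'-methoxyacetophenone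
Product: 18 1-[4-[5,7-dibenzyloxy-2-(4-benzyloxyphenyl)-4-oxochromen-8-yl]oxyphenyl]-3-(2,6-dihydroxy-4-methoxyphenyl)propane-1,3-dione, via acid chloride 17 (not isolated)
Conditions: (COCl)2, DMF (cat.), CH2Cl2, 0 °C → rt, evaporate; 16 (2.2 equiv), LiN(SiMe3)2 (6.6 equiv), THF, −78 → −10 °C; add 17 in THF, −78 °C → rt; aq. NH4Cl
Reagents that add atoms: oxalyl chloride, ClC(=O)C(Cl)=O (supplies only the chlorine of 17; no atom of it remains in 18)
Why: Acid chloride formation, then C-acylation of the lithium trianion of 16 (the polyanion variant of the Baker–Venkataraman flavone synthesis); any O-acylated material converges on the same diketone by acyl migration under the basic conditions, and the second equivalent of trianion takes up the acidic proton of the product so that no free amide base meets 17.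

Step 11
Reactants: 18 1-[4-[5,7-dibenzyloxy-2-(4-benzyloxyphenyl)-4-oxochromen-8-yl]oxyphenyl]-3-(2,6-dihydroxy-4-methoxyphenyl)propane-1,3-dione
Product: 19 5,7-dibenzyloxy-2-(4-benzyloxyphenyl)-8-[4-(5-hydroxy-7-methoxy-4-oxochromen-2-yl)phenoxy]chromen-4-one
Conditions: p-TsOH·H2O (0.2 equiv), toluene, 90 °C
Reagents that add atoms: none
Why: Acid-catalysed cyclodehydration of the o-hydroxyaryl 1,3-diketone (6-exo-trig hemiketal formation, then loss of water); the two phenols beside the ketone are equivalent, so either closure gives the 5-hydroxy-7-methoxyflavone, and a catalytic sulfonic acid at moderate temperature should leave the benzyl ethers in place.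

Step 12
Reactants: 19 5,7-dibenzyloxy-2-(4-benzyloxyphenyl)-8-[4-(5-hydroxy-7-methoxy-4-oxochromen-2-yl)phenoxy]chromen-4-one
Product: 20 5,7-dihydroxy-8-[4-(5-hydroxy-7-methoxy-4-oxochromen-2-yl)phenoxy]-2-(4-hydroxyphenyl)chromen-4-one (CNP0424791.0)
Conditions: H2 (1 atm), Pd/C (10%), THF/MeOH, rt
Reagents that add atoms: none
Why: Catalytic hydrogenolysis of three benzyl aryl ethers under neutral conditions; the methyl ether and the diaryl ether are stable, the conjugated C2-C3 double bonds of flavones are reduced much more slowly than benzyl C-O bonds are cleaved, and the absence of acid and base excludes a shift of the ether from C8 to C6 once O5 of unit 2 is free.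

## Compound list

1 | 2,4,6-trihydroxybenzaldehyde | O=Cc1c(O)cc(O)cc1O | starting material
2 | 2,4-dibenzyloxy-6-hydroxybenzaldehyde | O=Cc1c(O)cc(OCc2ccccc2)cc1OCc1ccccc1 | intermediate
3 | 2,4-dibenzyloxy-6-(methoxymethoxy)benzaldehyde | O=Cc1c(OCOC)cc(OCc2ccccc2)cc1OCc1ccccc1 | intermediate
4 | [2,4-dibenzyloxy-6-(methoxymethoxy)phenyl] formate | O=COc1c(OCOC)cc(OCc2ccccc2)cc1OCc1ccccc1 | intermediate
5 | 2,4-dibenzyloxy-6-(methoxymethoxy)phenol | Oc1c(OCOC)cc(OCc2ccccc2)cc1OCc1ccccc1 | intermediate
6 | methyl 4-fluorobenzoate | COC(=O)c1ccc(F)cc1 | starting material
7 | methyl 4-[2,4-dibenzyloxy-6-(methoxymethoxy)phenoxy]benzoate | COC(=O)c1ccc(Oc2c(OCOC)cc(OCc3ccccc3)cc2OCc2ccccc2)cc1 | intermediate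
8 | methyl 4-(2,4-dibenzyloxy-6-hydroxyphenoxy)benzoate | COC(=O)c1ccc(Oc2c(O)cc(OCc3ccccc3)cc2OCc2ccccc2)cc1 | intermediate
9 | methyl 4-(4,6-dibenzyloxy-3-formyl-2-hydroxyphenoxy)benzoate | COC(=O)c1ccc(Oc2c(O)c(C=O)c(OCc3ccccc3)cc2OCc2ccccc2)cc1 | intermediate
10 | 4-benzyloxybenzoic acid | OC(=O)c1ccc(OCc2ccccc2)cc1 | starting material
11 | 4-benzyloxybenzoyl chloride | ClC(=O)c1ccc(OCc2ccccc2)cc1 | intermediate
12 | 1-(4-benzyloxyphenyl)-2-(dimethyloxosulfanylidene)ethanone | CS(C)(=O)=CC(=O)c1ccc(OCc2ccccc2)cc1 | intermediate
13 | methyl 4-[4,6-dibenzyloxy-3-[3-(4-benzyloxyphenyl)-3-oxopropanoyl]-2-hydroxyphenoxy]benzoate | COC(=O)c1ccc(Oc2c(O)c(C(=O)CC(=O)c3ccc(OCc4ccccc4)cc3)c(OCc3ccccc3)cc2OCc2ccccc2)cc1 | intermediate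
14 | methyl 4-[5,7-dibenzyloxy-2-(4-benzyloxyphenyl)-4-oxochromen-8-yl]oxybenzoate | COC(=O)c1ccc(Oc2c(OCc3ccccc3)cc(OCc3ccccc3)c3c(=O)cc(-c4ccc(OCc5ccccc5)cc4)oc23)cc1 | intermediate
15 | 4-[5,7-dibenzyloxy-2-(4-benzyloxyphenyl)-4-oxochromen-8-yl]oxybenzoic acid | OC(=O)c1ccc(Oc2c(OCc3ccccc3)cc(OCc3ccccc3)c3c(=O)cc(-c4ccc(OCc5ccccc5)cc4)oc23)cc1 | intermediate
16 | 2',6'-dihydroxy-4'-methoxyacetophenone | CC(=O)c1c(O)cc(OC)cc1O | starting material
17 | 4-[5,7-dibenzyloxy-2-(4-benzyloxyphenyl)-4-oxochromen-8-yl]oxybenzoyl chloride | ClC(=O)c1ccc(Oc2c(OCc3ccccc3)cc(OCc3ccccc3)c3c(=O)cc(-c4ccc(OCc5ccccc5)cc4)oc23)cc1 | intermediate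
18 | 1-[4-[5,7-dibenzyloxy-2-(4-benzyloxyphenyl)-4-oxochromen-8-yl]oxyphenyl]-3-(2,6-dihydroxy-4-methoxyphenyl)propane-1,3-dione | COc1cc(O)c(C(=O)CC(=O)c2ccc(Oc3c(OCc4ccccc4)cc(OCc4ccccc4)c4c(=O)cc(-c5ccc(OCc6ccccc6)cc5)oc34)cc2)c(O)c1 | intermediate
19 | 5,7-dibenzyloxy-2-(4-benzyloxyphenyl)-8-[4-(5-hydroxy-7-methoxy-4-oxochromen-2-yl)phenoxy]chromen-4-one | COc1cc(O)c2c(=O)cc(-c3ccc(Oc4c(OCc5ccccc5)cc(OCc5ccccc5)c5c(=O)cc(-c6ccc(OCc7ccccc7)cc6)oc45)cc3)oc2c1 | intermediate
20 | 5,7-dihydroxy-8-[4-(5-hydroxy-7-methoxy-4-oxochromen-2-yl)phenoxy]-2-(4-hydroxyphenyl)chromen-4-one (CNP0424791.0) | COc1cc(O)c2c(=O)cc(-c3ccc(Oc4c(O)cc(O)c5c(=O)cc(-c6ccc(O)cc6)oc45)cc3)oc2c1 | target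

## Step count and least certain steps

Total: 12 steps. Longest linear sequence: 11 steps (steps 1 to 6 and 8 to 12, from 1 to 20); step 7 is a one-step branch.

Step 8 (key step). The formyl group of 9 is flanked on both sides and sits on a very electron-rich ring, so C-H activation or carbene transfer may be slow. That would give room to decarbonylation of the acyl-rhodium intermediate, to self-annulation of the ylide, and to Lewis-acid-induced loss of the benzyl ether next to the carbonyl. The fallback sets out from 9 and returns at 14 by polar chemistry. An excess of the lithium acetylide of commercial 1-benzyloxy-4-ethynylbenzene (n-BuLi, THF, −78 °C; the first equivalent forms the phenoxide) would add to the aldehyde and give methyl 4-[4,6-dibenzyloxy-3-[3-(4-benzyloxyphenyl)-1-hydroxyprop-2-ynyl]-2-hydroxyphenoxy]benzoate F1 (racemic; the carbinol centre disappears in the next operation). Oxidation with MnO2 in CH2Cl2 would give methyl 4-[4,6-dibenzyloxy-3-[3-(4-benzyloxyphenyl)prop-2-ynoyl]-2-hydroxyphenoxy]benzoate F2. Diethylamine in ethanol would then add to the ynone, and the C8a hydroxyl would displace the amine in a 6-endo sense to give 14.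

Step 4. A di-ortho-substituted, electron-rich phenoxide must add to a fluoroarene activated only by an ester, so the substitution may be slow. That leaves time for air oxidation of the phenoxide and for its attack on the ester (acyl or methyl transfer). The fallback sets out from 5 and returns at 7: copper-catalysed Ullmann-type coupling of 5 with methyl 4-iodobenzoate (CuI, picolinic acid, K3PO4, DMSO, 90 °C), a protocol suited to hindered phenols. It makes no new compound (F0).

Step 10. The acylation may be incomplete or unselective: the aggregated trianion may react slowly, proton transfer from the product may stop conversion, O-acylation or double acylation may compete, and the enolate may add to the pyranone of unit 2. The fallback sets out from 15 and 16 and returns at 18 by the classical two-stage sequence. Esterification (EDC·HCl, DMAP, CH2Cl2) would give the mono-ester (2-acetyl-3-hydroxy-5-methoxyphenyl) 4-[5,7-dibenzyloxy-2-(4-benzyloxyphenyl)-4-oxochromen-8-yl]oxybenzoate F3. Baker–Venkataraman rearrangement (KOt-Bu, THF, rt) would then move the acyl group from oxygen to carbon and give 18.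

Step 9. Hydroxide may attack C2 of the pyranone of unit 2 and open ring C, with possible retro-Claisen cleavage, while the electron-rich benzoate hydrolyses only slowly. The fallback sets out from 14 and returns at 18, bypassing 15 and 17: crossed Claisen condensation of the methyl ester of 14 with the lithium trianion of 16 (LiN(SiMe3)2, THF, −78 °C → rt), so that no hydroxide is used. It makes no new compound (F0). It is not the main line because an ester is a much weaker acylating agent than 17 towards the aggregated trianion.

Step 12. A C2-C3 double bond of either flavone may be over-reduced, or the reaction may stall after partial debenzylation because the polyphenolic intermediates precipitate on the catalyst. The fallback sets out from 19 and returns at 20: Lewis-acid debenzylation with BCl3 and pentamethylbenzene as cation scavenger (CH2Cl2, −78 °C). The methyl ether on O7 of unit 1 is not chelated and should survive. It makes no new compound (F0).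

## Further compounds

F1 | step 8 | methyl 4-[4,6-dibenzyloxy-3-[3-(4-benzyloxyphenyl)-1-hydroxyprop-2-ynyl]-2-hydroxyphenoxy]benzoate (racemic) | COC(=O)c1ccc(Oc2c(O)c(C(O)C#Cc3ccc(OCc4ccccc4)cc3)c(OCc3ccccc3)cc2OCc2ccccc2)cc1
F2 | step 8 | methyl 4-[4,6-dibenzyloxy-3-[3-(4-benzyloxyphenyl)prop-2-ynoyl]-2-hydroxyphenoxy]benzoate | COC(=O)c1ccc(Oc2c(O)c(C(=O)C#Cc3ccc(OCc4ccccc4)cc3)c(OCc3ccccc3)cc2OCc2ccccc2)cc1
F0 | step 4 | none | none
F3 | step 10 | (2-acetyl-3-hydroxy-5-methoxyphenyl) 4-[5,7-dibenzyloxy-2-(4-benzyloxyphenyl)-4-oxochromen-8-yl]oxybenzoate | CC(=O)c1c(O)cc(OC)cc1OC(=O)c1ccc(Oc2c(OCc3ccccc3)cc(OCc3ccccc3)c3c(=O)cc(-c4ccc(OCc5ccccc5)cc4)oc23)cc1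
F0 | step 9 | none | none
F0 | step 12 | none | none
A1 | alternative 1 | 7-methoxy-2-[4-[4-methoxy-2,4-bis(trimethylsilyloxy)buta-1,3-dienoxy]phenyl]-5-trimethylsilyloxychromen-4-one (double-bond geometry not defined) | COC(O[Si](C)(C)C)=CC(O[Si](C)(C)C)=COc1ccc(cc1)-c1cc(=O)c2c(O[Si](C)(C)C)cc(OC)cc2o1
A2 | alternative 1 | 2-(4-benzyloxyphenyl)-5-(phenylsulfinyl)pyran-4-one (racemic at sulfur) | O=c1cc(-c2ccc(OCc3ccccc3)cc2)occ1S(=O)c1ccccc1
A3 | alternative 1 | 2-(4-benzyloxyphenyl)-5,7-dihydroxy-8-[4-(5-hydroxy-7-methoxy-4-oxochromen-2-yl)phenoxy]chromen-4-one | COc1cc(O)c2c(=O)cc(-c3ccc(Oc4c(O)cc(O)c5c(=O)cc(-c6ccc(OCc7ccccc7)cc6)oc45)cc3)oc2c1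
A4 | alternative 1 | genkwanin, 5-hydroxy-2-(4-hydroxyphenyl)-7-methoxychromen-4-one | COc1cc(O)c2c(=O)cc(-c3ccc(O)cc3)oc2c1
A5 | alternative 2 | methyl coumalate, methyl 2-oxopyran-5-carboxylate | COC(=O)c1ccc(=O)oc1
A6 | alternative 2 | 1,5-dibenzyloxy-2-ethynyloxy-3-(methoxymethoxy)benzene | C#COc1c(OCOC)cc(OCc2ccccc2)cc1OCc1ccccc1
A7 | alternative 2 | methyl 4-[2,4-dibenzyloxy-6-(methoxymethoxy)phenoxy]benzoate (identical with 7) | COC(=O)c1ccc(Oc2c(OCOC)cc(OCc3ccccc3)cc2OCc2ccccc2)cc1
A8 | alternative 3 | methyl 4-[4-oxo-2-(triisopropylsilyloxy)cyclobut-2-enyl]oxybenzoate (racemic) | COC(=O)c1ccc(OC2C(=O)C=C2O[Si](C(C)C)(C(C)C)C(C)C)cc1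
A9 | alternative 3 | (triisopropylsilyloxy)ethyne | C#CO[Si](C(C)C)(C(C)C)C(C)C
A10 | alternative 3 | methyl 4-[2-hydroxy-4,6-bis(triisopropylsilyloxy)phenoxy]benzoate | COC(=O)c1ccc(Oc2c(O)cc(O[Si](C(C)C)(C(C)C)C(C)C)cc2O[Si](C(C)C)(C(C)C)C(C)C)cc1
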